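**Retrosynthetic overview**

1. Numbering used throughout: ring A = six-membered ring C1 (CH bearing CMe2), C2 (CH next to CHMe), C3 (CHMe), C4 (CH2), C5 (C=O), C6 (CH next to C=O); ring B = seven-membered ring C1, C6, C7 (CMe), C8 (CH2), C9 and C10 (the two CH–O, C9 next to C8), C11 (CMe2); ring C = cyclobutane C1, C2, C7, C6.
2. Target ⇐ bis-angeloylation of the trans-diol ⇐ debenzylation ⇐ cuprate methylation at C3 of a tricyclic enone (C5=O, C4=C3).
3. Tricyclic enone ⇐ one cationic cascade that forms C8–C9 (ring B) and then C2–C7 (ring C) from a monocyclic α-benzyloxy aldehyde carrying a silyl dienol ether and a cis isopropenyl group.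
4. Enabling feature: C7 (quaternary, methyl) and C8 (CH2) are the two carbons of an isopropenyl group on C6, C2 is the γ-carbon of the ring A enone C5(=O)–C4=C3 (the terminus of its dienol ether), and C9 is an oxygenated carbon next to oxygenated C10, i.e. a chelatable α-alkoxy aldehyde.
5. Cascade substrate ⇐ ring A by ring-closing metathesis ⇐ Ireland–Claisen rearrangement (sets C1 and C6) ⇐ (S)-pantolactone (supplies C1, C9, C10, C11 and the C10 stereocentre); ring order A, then B and C together.

Key step: step 15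

Remark: both ester groups are read as angelates ((Z)-2-methylbut-2-enoates) and the two acyloxy groups as trans on ring B, as the SMILES specifies.

**Route**

Step 1
Reactants: 1 (S)-pantolactone
Product: 2 (3S)-3-(benzyloxy)-4,4-dimethyloxolan-2-one
Conditions: BnOC(=NH)CCl3, TfOH (5 mol %), CH2Cl2/cyclohexane, 0 to 25 °C
Reagents that add atoms: benzyl 2,2,2-trichloroacetimidate, N=C(OCc1ccccc1)C(Cl)(Cl)Cl
Why: acid-catalysed O-benzylation by the trichloroacetimidate method needs no base, so the lactone α-carbon (the later C10, S) should not epimerise.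

Step 2
Reactants: 2 (3S)-3-(benzyloxy)-4,4-dimethyloxolan-2-one
Product: 3 (2S)-2-(benzyloxy)-3,3-dimethylbutane-1,4-diol
Conditions: LiAlH4, THF, 0 °C; aqueous NaOH work-up
Reagents that add atoms: none
Why: hydride reduction of the lactone gives the 1,4-diol and leaves the benzyl ether and C10 untouched.

Step 3
Reactants: 3 (2S)-2-(benzyloxy)-3,3-dimethylbutane-1,4-diol
Product: 4 (2S)-2-(benzyloxy)-4-hydroxy-3,3-dimethylbutyl pivalate
Conditions: t-BuCOCl (1.05 equiv), pyridine, CH2Cl2, −20 °C
Reagents that add atoms: pivaloyl chloride, CC(C)(C)C(=O)Cl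
Why: the C9 hydroxyl is less hindered than the neopentyl C1 hydroxyl next to the quaternary carbon, so the bulky acyl chloride should acylate it selectively.

Step 4
Reactants: 4 (2S)-2-(benzyloxy)-4-hydroxy-3,3-dimethylbutyl pivalate
Product: 5 (2S)-2-(benzyloxy)-3,3-dimethyl-4-oxobutyl pivalate
Conditions: (n-Pr4N)RuO4 (5 mol %), N-methylmorpholine N-oxide, 4 Å molecular sieves, CH2Cl2, 25 °C
Reagents that add atoms: none
Why: Ley–Griffith oxidation of the primary alcohol gives an aldehyde that has no α-hydrogen and cannot epimerise or enolise.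

Step 5
Reactants: 5 (2S)-2-(benzyloxy)-3,3-dimethyl-4-oxobutyl pivalate; 6 dimethyl (2-oxopropyl)phosphonate
Product: 7 (2S,4E)-2-(benzyloxy)-3,3-dimethyl-6-oxohept-4-en-1-yl pivalate
Conditions: LiCl, i-Pr2NEt, MeCN, 25 °C
Reagents that add atoms: none
Why: Horner–Wadsworth–Emmons olefination under Masamune–Roush conditions should give the (E)-enone under base mild enough to spare the pivalate.

Step 6
Reactants: 7 (2S,4E)-2-(benzyloxy)-3,3-dimethyl-6-oxohept-4-en-1-yl pivalate
Product: 8 (2S,4E,6R)-2-(benzyloxy)-6-hydroxy-3,3-dimethylhept-4-en-1-yl pivalate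
Conditions: (S)-2-methyl-CBS-oxazaborolidine (20 mol %), BH3·SMe2, THF, −30 °C
Reagents that add atoms: none
Why: in the Corey–Bakshi–Shibata reduction the alkenyl group acts as the large substituent, so the (S)-catalyst should give the (R)-allylic alcohol whose configuration is later relayed to C1.

Step 7
Reactants: 8 (2S,4E,6R)-2-(benzyloxy)-6-hydroxy-3,3-dimethylhept-4-en-1-yl pivalate; 9 3-methylbut-3-enoic acid
Product: 10 (2R,3E,6S)-6-(benzyloxy)-5,5-dimethyl-7-(pivaloyloxy)hept-3-en-2-yl 3-methylbut-3-enoate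
Conditions: DCC, DMAP (5 mol %), CH2Cl2, 0 °C
Reagents that add atoms: none
Why: Steglich esterification at 0 °C with little DMAP should acylate the allylic alcohol without moving the β,γ-double bond of the acid into conjugation.

Step 8
Reactants: 10 (2R,3E,6S)-6-(benzyloxy)-5,5-dimethyl-7-(pivaloyloxy)hept-3-en-2-yl 3-methylbut-3-enoate
Product: 13 (2R,3S,4E)-3-[(3S)-3-(benzyloxy)-2-methyl-4-(pivaloyloxy)butan-2-yl]-2-(prop-1-en-2-yl)hex-4-enoic acid, via silyl ketene acetal 11 (not isolated), via trimethylsilyl ester 12 (not isolated)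
Conditions: LiN(i-Pr)2, THF, −78 °C; Me3SiCl/Et3N; −78 to 55 °C; 1 M HCl work-up
Reagents that add atoms: none
Why: in the Ireland–Claisen rearrangement kinetic enolisation should give the (E)-silyl ketene acetal, and a chair transition state with the carbinol methyl group equatorial transfers the (R)-carbinol configuration to C1 (S) and gives the anti acid, in which the isopropenyl group on C6 (R) is cis to the C1 side chain in the later ring A.

Step 9
Reactants: 13 (2R,3S,4E)-3-[(3S)-3-(benzyloxy)-2-methyl-4-(pivaloyloxy)butan-2-yl]-2-(prop-1-en-2-yl)hex-4-enoic acid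
Product: 14 (2R,3S,4E)-3-[(3S)-3-(benzyloxy)-2-methyl-4-(pivaloyloxy)butan-2-yl]-N-methoxy-N-methyl-2-(prop-1-en-2-yl)hex-4-enamide
Conditions: MeNH(OMe)·HCl, EDC·HCl, HOBt, N-methylmorpholine, CH2Cl2, 0 to 25 °C
Reagents that add atoms: N,O-dimethylhydroxylamine hydrochloride, CNOC.Cl
Why: carbodiimide coupling through the hydroxybenzotriazole ester under weak base should form the Weinreb amide without epimerising C6 or conjugating the isopropenyl group.

Step 10
Reactants: 14 (2R,3S,4E)-3-[(3S)-3-(benzyloxy)-2-methyl-4-(pivaloyloxy)butan-2-yl]-N-methoxy-N-methyl-2-(prop-1-en-2-yl)hex-4-enamide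
Product: 15 (5R,6S,7E)-6-[(3S)-3-(benzyloxy)-2-methyl-4-(pivaloyloxy)butan-2-yl]-5-(prop-1-en-2-yl)nona-1,7-dien-4-one
Conditions: allylmagnesium bromide (1.2 equiv), THF, −78 °C; pH 7 buffer
Reagents that add atoms: allylmagnesium bromide, C=CC[Mg]Br
Why: Grignard addition to the Weinreb amide stops at the chelated tetrahedral intermediate and gives the allyl ketone on buffered work-up, and the low temperature spares the pivalate and the acidic C6–H.

Step 11
Reactants: 15 (5R,6S,7E)-6-[(3S)-3-(benzyloxy)-2-methyl-4-(pivaloyloxy)butan-2-yl]-5-(prop-1-en-2-yl)nona-1,7-dien-4-one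
Product: 16 (5S,6R)-5-[(3S)-3-(benzyloxy)-2-methyl-4-(pivaloyloxy)butan-2-yl]-6-(prop-1-en-2-yl)cyclohex-3-en-1-one (cis)
Conditions: first-generation Grubbs catalyst RuCl2(=CHPh)(PCy3)2 (10 mol %), CH2Cl2 (5 mM), 40 °C
Reagents that add atoms: none
Why: ring-closing metathesis between the allyl and propenyl groups closes ring A with loss of propene, and the first-generation catalyst engages 1,1-disubstituted alkenes poorly, so the isopropenyl group should stay out.

Step 12
Reactants: 16 (5S,6R)-5-[(3S)-3-(benzyloxy)-2-methyl-4-(pivaloyloxy)butan-2-yl]-6-(prop-1-en-2-yl)cyclohex-3-en-1-one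
Product: 17 (2S)-2-(benzyloxy)-3-methyl-3-[(1S,6R)-6-(prop-1-en-2-yl)-5-(triisopropylsilyloxy)cyclohexa-2,4-dien-1-yl]butyl pivalate
Conditions: i-Pr3SiOTf, Et3N, CH2Cl2, −78 °C
Reagents that add atoms: triisopropylsilyl trifluoromethanesulfonate, CC(C)[Si](OS(=O)(=O)C(F)(F)F)(C(C)C)C(C)C
Why: soft enolisation should remove the doubly activated (α and allylic) and accessible C4 proton instead of the hindered tertiary C6–H, giving the linear 1-silyloxy-1,3-diene with C6 intact.

Step 13
Reactants: 17 (2S)-2-(benzyloxy)-3-methyl-3-[(1S,6R)-6-(prop-1-en-2-yl)-5-(triisopropylsilyloxy)cyclohexa-2,4-dien-1-yl]butyl pivalate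
Product: 18 (2S)-2-(benzyloxy)-3-methyl-3-[(1S,6R)-6-(prop-1-en-2-yl)-5-(triisopropylsilyloxy)cyclohexa-2,4-dien-1-yl]butan-1-ol
Conditions: i-Bu2AlH (2.5 equiv), CH2Cl2, −78 °C; Rochelle salt work-up
Reagents that add atoms: none
Why: reductive cleavage of the pivalate by the aluminium hydride at low temperature leaves the silyl dienol ether and the benzyl ether untouched.

Step 14
Reactants: 18 (2S)-2-(benzyloxy)-3-methyl-3-[(1S,6R)-6-(prop-1-en-2-yl)-5-(triisopropylsilyloxy)cyclohexa-2,4-dien-1-yl]butan-1-ol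
Product: 19 (2S)-2-(benzyloxy)-3-methyl-3-[(1S,6R)-6-(prop-1-en-2-yl)-5-(triisopropylsilyloxy)cyclohexa-2,4-dien-1-yl]butanal
Conditions: (n-Pr4N)RuO4 (5 mol %), N-methylmorpholine N-oxide, 4 Å molecular sieves, CH2Cl2, 0 °C
Reagents that add atoms: none
Why: Ley–Griffith oxidation under neutral conditions should give the α-benzyloxy aldehyde without hydrolysing the dienol ether or epimerising C10.

Step 15
Reactants: 19 (2S)-2-(benzyloxy)-3-methyl-3-[(1S,6R)-6-(prop-1-en-2-yl)-5-(triisopropylsilyloxy)cyclohexa-2,4-dien-1-yl]butanal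
Product: 21 tricyclic enone (rings A, B and C closed; C5=O, C4=C3, no C3 methyl; C9–OH (S) free, C10–OBn (S); C1, C2, C6, C7 as in the target), via tertiary carbocation 20 (not isolated)
Conditions: SnCl4 (1.1 equiv), 2,6-di-tert-butyl-4-methylpyridine (0.2 equiv), CH2Cl2, −78 °C, slow addition of 19 (final 1 mM); aqueous NaHCO3
Reagents that add atoms: none
Why: Proposed new method: SnCl4 chelated between the C9 aldehyde oxygen and the C10 benzyloxy group activates the carbonyl for Prins-type attack by the isopropenyl CH2 (C8), which closes ring B in a 7-endo-trig mode and leaves a tertiary cation at C7 (20); this cation sits pseudoaxially over ring A and is captured by the γ-carbon C2 of the silyl dienol ether, closing ring C in a 4-exo-trig mode, and loss of the silyl group from the resulting oxocarbenium ion makes the sequence irreversible. The closest known reaction types are the SnCl4-promoted chelation-controlled type 2 carbonyl-ene/Prins reaction of α-benzyloxy aldehydes with 1,1-disubstituted alkenes, the Lewis acid-mediated tert-alkylation of silyl enol ethers with the γ-selectivity of vinylogous Mukaiyama reactions, and the presumed biosynthetic closure of a himachalyl-type cation to the longipinyl cation; new are their combination and the closure of a four-membered ring by a tertiary cation. C9 is set by the Cram-chelate model (attack on the aldehyde face away from C11 gives the 9,10-syn, that is ring-trans, oxygen pattern), C7 by the tether (C8 can bridge to C9 only on the face of ring A opposite to C5), and C2 by the cis C1/C6 relationship, which delivers C7 to the diene terminus on its own face. The step needs the aldehyde to react with the weakly nucleophilic isopropenyl group and not with the dienol ether (vinylogous Mukaiyama aldol, within or between molecules), and needs attack at C2 and not at C4: A(1,2) strain with the bulky silyloxy group holds the isopropenyl group pseudoaxial and so the cis side chain pseudoequatorial, a geometry in which C9 can reach C8 but not the π-lobes at C2 or C4, high dilution with slow addition suppresses bimolecular aldol reaction, and attack at C2 gives the conjugated enone with a cyclobutane instead of a more strained cyclobutanone.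

Step 16
Reactants: 21 tricyclic enone
Product: 22 tricyclic ketone (as 21 but C3 saturated and carrying the methyl group; C4 = CH2)
Conditions: Me2CuLi (3 equiv), Et2O, −78 to −30 °C; aqueous NH4Cl/NH3
Reagents that add atoms: lithium dimethylcuprate, [Li+].C[Cu-]C
Why: conjugate addition of the Gilman cuprate to this verbenone-type enone should occur from the face of the C1–H bridge, away from the C7 methyl group that shields the other face, which places the C3 methyl group trans to C7 as in the target.

Step 17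
Reactants: 22 tricyclic ketone
Product: 23 tricyclic 9,10-trans-diol (ring system and all stereocentres of the target; C9–OH, C10–OH)
Conditions: H2 (1 atm), Pd(OH)2/C, EtOAc, 25 °C
Reagents that add atoms: none
Why: hydrogenolysis removes the benzyl ether at a stage where no C=C bond is left, and the ketone and the cyclobutane are stable to these conditions.

Step 18
Reactants: 23 tricyclic 9,10-trans-diol; 24 angelic acid
Product: 26 CNP0109825.1 (9,10-bis-angelate), via mixed anhydride 25 (not isolated)
Conditions: 24 (4 equiv), 2,4,6-trichlorobenzoyl chloride, Et3N, toluene, 25 °C; then 23, 80 °C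
Reagents that add atoms: none
Why: acylation by the Yamaguchi-type mixed anhydride without a nucleophilic catalyst should esterify both hindered secondary hydroxyl groups while keeping the (Z)-geometry of the angeloyl group.

**Compound list**

1 | (S)-pantolactone | CC1(C)COC(=O)[C@H]1O | starting material
2 | (3S)-3-(benzyloxy)-4,4-dimethyloxolan-2-one | CC1(C)COC(=O)[C@H]1OCc1ccccc1 | intermediate
3 | (2S)-2-(benzyloxy)-3,3-dimethylbutane-1,4-diol | OC[C@@H](OCc1ccccc1)C(C)(C)CO | intermediate
4 | (2S)-2-(benzyloxy)-4-hydroxy-3,3-dimethylbutyl pivalate | CC(C)(C)C(=O)OC[C@@H](OCc1ccccc1)C(C)(C)CO | intermediate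
5 | (2S)-2-(benzyloxy)-3,3-dimethyl-4-oxobutyl pivalate | CC(C)(C)C(=O)OC[C@@H](OCc1ccccc1)C(C)(C)C=O | intermediate
6 | dimethyl (2-oxopropyl)phosphonate | COP(=O)(CC(C)=O)OC | starting material
7 | (2S,4E)-2-(benzyloxy)-3,3-dimethyl-6-oxohept-4-en-1-yl pivalate | CC(=O)/C=C/C(C)(C)[C@@H](COC(=O)C(C)(C)C)OCc1ccccc1 | intermediate
8 | (2S,4E,6R)-2-(benzyloxy)-6-hydroxy-3,3-dimethylhept-4-en-1-yl pivalate | C[C@@H](O)/C=C/C(C)(C)[C@@H](COC(=O)C(C)(C)C)OCc1ccccc1 | intermediate
9 | 3-methylbut-3-enoic acid | C=C(C)CC(=O)O | starting material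
10 | (2R,3E,6S)-6-(benzyloxy)-5,5-dimethyl-7-(pivaloyloxy)hept-3-en-2-yl 3-methylbut-3-enoate | C[C@@H](OC(=O)CC(C)=C)/C=C/C(C)(C)[C@@H](COC(=O)C(C)(C)C)OCc1ccccc1 | intermediate
11 | (E)-trimethylsilyl ketene acetal of 10 | CC(=C)/C=C(/O[Si](C)(C)C)O[C@H](C)/C=C/C(C)(C)[C@@H](COC(=O)C(C)(C)C)OCc1ccccc1 | intermediate
12 | trimethylsilyl ester of 13 | C/C=C/[C@@H]([C@H](C(C)=C)C(=O)O[Si](C)(C)C)C(C)(C)[C@@H](COC(=O)C(C)(C)C)OCc1ccccc1 | intermediate
13 | (2R,3S,4E)-3-[(3S)-3-(benzyloxy)-2-methyl-4-(pivaloyloxy)butan-2-yl]-2-(prop-1-en-2-yl)hex-4-enoic acid | C/C=C/[C@@H]([C@H](C(C)=C)C(=O)O)C(C)(C)[C@@H](COC(=O)C(C)(C)C)OCc1ccccc1 | intermediate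
14 | N-methoxy-N-methyl amide of 13 | C/C=C/[C@@H]([C@H](C(C)=C)C(=O)N(C)OC)C(C)(C)[C@@H](COC(=O)C(C)(C)C)OCc1ccccc1 | intermediate
15 | (5R,6S,7E)-6-[(3S)-3-(benzyloxy)-2-methyl-4-(pivaloyloxy)butan-2-yl]-5-(prop-1-en-2-yl)nona-1,7-dien-4-one | C=CCC(=O)[C@@H](C(C)=C)[C@H](/C=C/C)C(C)(C)[C@@H](COC(=O)C(C)(C)C)OCc1ccccc1 | intermediate
16 | (5S,6R)-5-[(3S)-3-(benzyloxy)-2-methyl-4-(pivaloyloxy)butan-2-yl]-6-(prop-1-en-2-yl)cyclohex-3-en-1-one | C=C(C)[C@@H]1C(=O)CC=C[C@@H]1C(C)(C)[C@@H](COC(=O)C(C)(C)C)OCc1ccccc1 | intermediate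
17 | (2S)-2-(benzyloxy)-3-methyl-3-[(1S,6R)-6-(prop-1-en-2-yl)-5-(triisopropylsilyloxy)cyclohexa-2,4-dien-1-yl]butyl pivalate | C=C(C)[C@@H]1C(O[Si](C(C)C)(C(C)C)C(C)C)=CC=C[C@@H]1C(C)(C)[C@@H](COC(=O)C(C)(C)C)OCc1ccccc1 | intermediate
18 | (2S)-2-(benzyloxy)-3-methyl-3-[(1S,6R)-6-(prop-1-en-2-yl)-5-(triisopropylsilyloxy)cyclohexa-2,4-dien-1-yl]butan-1-ol | C=C(C)[C@@H]1C(O[Si](C(C)C)(C(C)C)C(C)C)=CC=C[C@@H]1C(C)(C)[C@@H](CO)OCc1ccccc1 | intermediate
19 | (2S)-2-(benzyloxy)-3-methyl-3-[(1S,6R)-6-(prop-1-en-2-yl)-5-(triisopropylsilyloxy)cyclohexa-2,4-dien-1-yl]butanal | C=C(C)[C@@H]1C(O[Si](C(C)C)(C(C)C)C(C)C)=CC=C[C@@H]1C(C)(C)[C@@H](C=O)OCc1ccccc1 | intermediate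
20 | zwitterion after closure of ring B: tertiary carbocation at C7, C9–O bound to tetrachlorostannate, dienol ether intact | Cl[Sn-](Cl)(Cl)(Cl)O[C@H]1C[C+](C)[C@@H]2C(O[Si](C(C)C)(C(C)C)C(C)C)=CC=C[C@@H]2C(C)(C)[C@@H]1OCc1ccccc1 | intermediate
21 | tricyclic enone: C5=O, C4=C3, C9–OH (S), C10–OBn (S), C7 methyl, C11 gem-dimethyl | O[C@H]1C[C@]2(C)[C@@H]3[C@@H]([C@H]2C(=O)C=C3)C(C)(C)[C@@H]1OCc1ccccc1 | intermediate
22 | tricyclic ketone: as 21 with C3 methyl (trans to C7) and C4 = CH2 | O[C@H]1C[C@]2(C)[C@@H]3[C@@H]([C@H]2C(=O)C[C@H]3C)C(C)(C)[C@@H]1OCc1ccccc1 | intermediate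
23 | tricyclic (9S,10S)-trans-diol with the C5 ketone | O[C@H]1C[C@]2(C)[C@@H]3[C@@H]([C@H]2C(=O)C[C@H]3C)C(C)(C)[C@@H]1O | intermediate
24 | angelic acid ((Z)-2-methylbut-2-enoic acid) | C/C=C(/C)C(=O)O | starting material
25 | angelic 2,4,6-trichlorobenzoic anhydride | C/C=C(/C)C(=O)OC(=O)c1c(Cl)cc(Cl)cc1Cl | intermediate
26 | CNP0109825.1 | C/C=C(/C)C(=O)O[C@H]1C[C@]2(C)[C@@H]3[C@@H]([C@H]2C(=O)C[C@H]3C)C(C)(C)[C@@H]1OC(=O)/C(C)=C\C | target

Total step count: 18. Longest linear sequence: 18 steps (from 1).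

**Steps most likely to fail**

1. Step 15 (Proposed new method). The dienol ether may add to the aldehyde in a vinylogous Mukaiyama aldol reaction (five-membered ring or oligomers) faster than the isopropenyl group does, or the C7 cation may lose a proton before ring C closes.

2. Step 12. Deprotonation may occur at C6 instead of C4 (cross-conjugated enol ether, loss of the C6 stereocentre), or the ring double bond may move into conjugation before silylation. The fallback replaces kinetic by thermodynamic control; it sets out from 16 and comes back at 17. Ketone 16 is isomerised on purpose with DBU in CH2Cl2 to the conjugated enone F1, which is silylated under equilibrating conditions (i-Pr3SiOTf, Et3N, 25 °C). The linear dienol ether is the thermodynamic isomer, and A(1,2) strain with the silyloxy group favours the isomer with a pseudoaxial isopropenyl group cis to the pseudoequatorial side chain, so C6 should be corrected and not lost.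

3. Step 18. Acylation of the hindered C10 hydroxyl may stay incomplete, and the angeloyl group may isomerise to the tigloyl group under forcing conditions. The fallback builds the (Z)-alkenes on the molecule; it sets out from 23 and comes back at 26. Diol 23 is esterified with 2-[bis(2,2,2-trifluoroethoxy)phosphoryl]propanoic acid (DCC, DMAP, CH2Cl2) to give the bis(phosphonopropionate) F2. Still–Gennari olefination with acetaldehyde (KN(SiMe3)2, 18-crown-6, THF, −78 °C) should then form both (Z)-2-methylbut-2-enoates; the phosphonate α-hydrogens are far more acidic than those of the ketone.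

Further compounds
F1 | step 12 | (5S,6R)-5-[(3S)-3-(benzyloxy)-2-methyl-4-(pivaloyloxy)butan-2-yl]-6-(prop-1-en-2-yl)cyclohex-2-en-1-one | C=C(C)[C@@H]1C(=O)C=CC[C@@H]1C(C)(C)[C@@H](COC(=O)C(C)(C)C)OCc1ccccc1
F2 | step 18 | 9,10-bis{2-[bis(2,2,2-trifluoroethoxy)phosphoryl]propanoate} of 23 | CC(C(=O)O[C@H]1C[C@]2(C)[C@@H]3[C@@H]([C@H]2C(=O)C[C@H]3C)C(C)(C)[C@@H]1OC(=O)C(C)P(=O)(OCC(F)(F)F)OCC(F)(F)F)P(=O)(OCC(F)(F)F)OCC(F)(F)F
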